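The route is disconnected at the C4a–C8a bond of ring A. Ring A is a phloroglucinol in which the acyl-bearing C4a lies between the oxygenated C5 and C8a and para to C7–OMe, the oxygen pattern of a folded tetraketide. A 4-methoxy-2-pyranone carrying an O-benzylferuloylmethyl chain at C6 is that tetraketide in masked form. Magnesium methoxide opens the lactone and a Claisen closure builds carbocyclic ring A in one operation, giving the 2',6'-dihydroxy-4'-methoxychalcone with the 7-OMe already differentiated. Ring C is then closed oxidatively, C3 is hydroxylated, the lone hydroxyl is sulfated and both benzyl ethers are removed by hydrogenolysis.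

Key step: step 3

Remark on the chemistry: the target has no stereocentre, so no enantiocontrol is required; it is drawn as the free hydrogen sulfate, which is acid-labile, so it would be liberated cold in the last operation and freeze-dried at once.

Step 1
Reactants: 1 4-(benzyloxy)-3-methoxybenzaldehyde; 2 diethyl {2-[methoxy(methyl)amino]-2-oxoethyl}phosphonate
Product: 3 (2E)-3-[4-(benzyloxy)-3-methoxyphenyl]-N-methoxy-N-methylprop-2-enamide
Conditions: NaH, THF, 0 °C → rt
Reagents that add atoms: none
Why: Horner–Wadsworth–Emmons olefination of a non-enolisable aryl aldehyde with the stabilised phosphonate anion should give the E-enamide directly, with no stereocentre formed.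

Step 2
Reactants: 4 4-methoxy-6-methyl-2H-pyran-2-one; 3 (2E)-3-[4-(benzyloxy)-3-methoxyphenyl]-N-methoxy-N-methylprop-2-enamide
Product: 7 6-[(3E)-4-[4-(benzyloxy)-3-methoxyphenyl]-2-oxobut-3-en-1-yl]-4-methoxy-2H-pyran-2-one, via lithiated pyranone 5 (not isolated), via tetrahedral lithium adduct 6 (not isolated)
Conditions: 4 (2 equiv), LDA (commercial solution, 2 equiv), THF, −78 °C; then 3 (1 equiv), −78 → −30 °C; cold 1 M HCl
Reagents that add atoms: none
Why: Deprotonation of the C6 methyl group gives a vinylogous ester enolate that undergoes acyl substitution on the Weinreb amide (Weinreb ketone synthesis); the chelated adduct 6 persists until the acidic quench, so over-addition is excluded and the acidic methylene of 7 never meets the anion, while the hard lithium nucleophile and the poor acceptor character of an enamide favour 1,2-attack.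

Step 3
Reactants: 7 6-[(3E)-4-[4-(benzyloxy)-3-methoxyphenyl]-2-oxobut-3-en-1-yl]-4-methoxy-2H-pyran-2-one
Product: 9 (E)-4-benzyloxy-2',6'-dihydroxy-3,4'-dimethoxychalcone, via ring-opened magnesium diketonate 8 (not isolated)
Conditions: Mg(OMe)2 (commercial solution, ca. 5 equiv), MeOH, reflux; then cold 1 M HCl
Reagents that add atoms: none
Why: Methoxide adds to the lactone carbonyl (pyranone C2) and opens the ring to the methyl (2E)-3-methoxy-5,7-dioxo enoate, held as its magnesium 5,7-diketonate 8; the carbon between the two ketones then attacks the ester carbonyl, methoxide leaves, and enolisation of the cyclohexenedione gives the aromatic ring, so the former lactone carbonyl and ring oxygen become the two phenols flanking the cinnamoyl group. The closest known reaction type is the base-mediated Claisen (Dieckmann-type) recyclisation of 6-(2-oxoalkyl)-4-methoxy-2-pyranones and 3,5,7-triketo esters to acylphloroglucinols. Ring A is closed by a 6-exo-trig acyl substitution that forms the future C4a–C8a bond. No stereocentre is created and the E-enone is not touched. The step needs C-acylation to win over aldol closure, re-lactonisation, 4-pyranone formation and conjugate addition of methoxide: the methyl enol ether keeps chain C2 sp2 and non-nucleophilic, which blocks the resorcylate-forming aldol mode, and its E geometry, inherited from the ring, holds the ester beside the diketone, while Mg2+ chelation activates the ester and steers reaction to the central diketone carbon, and methoxide addition to the enone is reversible.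

Step 4
Reactants: 9 (E)-4-benzyloxy-2',6'-dihydroxy-3,4'-dimethoxychalcone
Product: 10 2-[4-(benzyloxy)-3-methoxyphenyl]-5-hydroxy-7-methoxy-4H-chromen-4-one
Conditions: I2 (10 mol%), DMSO, 120 °C
Reagents that add atoms: none
Why: Iodine-catalysed oxidative cyclisation of a 2'-hydroxychalcone in DMSO (oxa-Michael closure, then iodination–dehydroiodination with DMSO reoxidising HI) should give the flavone; the two ortho phenols are equivalent, any flavanone isomer carried over from step 3 converges on the same product, and the second phenol ends as the chelated 5-OH.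

Step 5
Reactants: 10 2-[4-(benzyloxy)-3-methoxyphenyl]-5-hydroxy-7-methoxy-4H-chromen-4-one
Product: 11 5-(benzyloxy)-2-[4-(benzyloxy)-3-methoxyphenyl]-7-methoxy-4H-chromen-4-one
Conditions: BnBr, K2CO3, DMF, 70 °C
Reagents that add atoms: benzyl bromide BrCc1ccccc1
Why: Williamson etherification of the only hydroxyl present; the chelated 5-OH needs a polar aprotic solvent and heat but has no competitor, and masking it protects the phenol from the dioxirane and later leaves C3–OH as the sole site for sulfation.

Step 6
Reactants: 11 5-(benzyloxy)-2-[4-(benzyloxy)-3-methoxyphenyl]-7-methoxy-4H-chromen-4-one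
Product: 13 5-(benzyloxy)-2-[4-(benzyloxy)-3-methoxyphenyl]-3-hydroxy-7-methoxy-4H-chromen-4-one, via flavone 2,3-epoxide 12 (not isolated)
Conditions: DMDO (pre-formed acetone solution), CH2Cl2, 0 °C → rt; concentrate; p-TsOH (cat.), CH2Cl2, rt
Reagents that add atoms: dimethyldioxirane CC1(C)OO1
Why: Dioxirane epoxidation of the C2=C3 enol-ether double bond gives the racemic cis-fused epoxide 12, which under acid opens at C2 (cation stabilised by O1 and the aryl ring) and loses H3 to give the 3-hydroxyflavone, destroying both transient stereocentres; the sequence is established for benzyl-protected flavones.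

Step 7
Reactants: 13 5-(benzyloxy)-2-[4-(benzyloxy)-3-methoxyphenyl]-3-hydroxy-7-methoxy-4H-chromen-4-one
Product: 14 triethylammonium 5,4'-di-O-benzylrhamnazin 3-sulfate
Conditions: SO3·NEt3 (excess), Et3N, DMF, 60 °C; chromatography with Et3N-buffered eluent
Reagents that add atoms: sulfur trioxide–triethylamine complex CC[N+](CC)(CC)S(=O)(=O)[O-]
Why: O-Sulfation of a hydroxyl with an amine–sulfur trioxide complex; C3–OH is the only free hydroxyl in 13, so the site is unambiguous, and the product is kept as its ammonium salt to avoid acid-promoted desulfation.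

Step 8
Reactants: 14 triethylammonium 5,4'-di-O-benzylrhamnazin 3-sulfate
Product: 16 rhamnazin 3-O-sulfate, via triethylammonium rhamnazin 3-sulfate 15 (not isolated)
Conditions: H2 (1 atm), 10% Pd/C, THF/MeOH, rt; filter; Dowex 50W (H+ form), MeOH/H2O, 0 °C; freeze-dry
Reagents that add atoms: none
Why: Catalytic hydrogenolysis should cleave both benzyl ethers while leaving the aryl sulfate and the chromone C2=C3 bond intact (a known deprotection for benzylated flavonoid sulfates), and a brief cold pass through a sulfonic acid resin exchanges triethylammonium for a proton to give the hydrogen sulfate as drawn.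

Compound list
1 | 4-(benzyloxy)-3-methoxybenzaldehyde (O-benzylvanillin) | COc1cc(C=O)ccc1OCc1ccccc1 | starting material
2 | diethyl {2-[methoxy(methyl)amino]-2-oxoethyl}phosphonate | CCOP(=O)(OCC)CC(=O)N(C)OC | starting material
3 | (2E)-3-[4-(benzyloxy)-3-methoxyphenyl]-N-methoxy-N-methylprop-2-enamide | CON(C)C(=O)/C=C/c1ccc(OCc2ccccc2)c(OC)c1 | intermediate
4 | 4-methoxy-6-methyl-2H-pyran-2-one | COC1=CC(=O)OC(C)=C1 | starting material
5 | 6-(lithiomethyl)-4-methoxy-2H-pyran-2-one (lithiated pyranone, formed in the flask) | [Li]CC1=CC(OC)=CC(=O)O1 | intermediate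
6 | lithium alkoxide of the tetrahedral adduct of 5 with 3 (racemic, formed in the flask; the stereocentre is lost on collapse) | COC1=CC(=O)OC(CC([O-])(N(C)OC)/C=C/c2ccc(OCc3ccccc3)c(OC)c2)=C1.[Li+] | intermediate
7 | 6-[(3E)-4-[4-(benzyloxy)-3-methoxyphenyl]-2-oxobut-3-en-1-yl]-4-methoxy-2H-pyran-2-one | COC1=CC(=O)OC(CC(=O)/C=C/c2ccc(OCc3ccccc3)c(OC)c2)=C1 | intermediate
8 | methoxymagnesium 5,7-diketonate of methyl (2E,8E)-9-[4-(benzyloxy)-3-methoxyphenyl]-3-methoxy-5,7-dioxonona-2,8-dienoate (formed in the flask) | COC(=O)/C=C(/OC)CC(=O)[CH-]C(=O)/C=C/c1ccc(OCc2ccccc2)c(OC)c1.[Mg+2].C[O-] | intermediate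
9 | (E)-4-benzyloxy-2',6'-dihydroxy-3,4'-dimethoxychalcone | COc1cc(O)c(C(=O)/C=C/c2ccc(OCc3ccccc3)c(OC)c2)c(O)c1 | intermediate
10 | 2-[4-(benzyloxy)-3-methoxyphenyl]-5-hydroxy-7-methoxy-4H-chromen-4-one (4'-O-benzylvelutin) | COc1cc(O)c2c(=O)cc(-c3ccc(OCc4ccccc4)c(OC)c3)oc2c1 | intermediate
11 | 5-(benzyloxy)-2-[4-(benzyloxy)-3-methoxyphenyl]-7-methoxy-4H-chromen-4-one | COc1cc(OCc5ccccc5)c2c(=O)cc(-c3ccc(OCc4ccccc4)c(OC)c3)oc2c1 | intermediate
12 | rac-2,3-epoxide of 11 (cis ring fusion, one enantiomer drawn, formed in the flask) | COc1cc(OCc5ccccc5)c2c(c1)O[C@]3(c6ccc(OCc4ccccc4)c(OC)c6)O[C@@H]3C2=O | intermediate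
13 | 5-(benzyloxy)-2-[4-(benzyloxy)-3-methoxyphenyl]-3-hydroxy-7-methoxy-4H-chromen-4-one (5,4'-di-O-benzylrhamnazin) | COc1cc(OCc5ccccc5)c2c(=O)c(O)c(-c3ccc(OCc4ccccc4)c(OC)c3)oc2c1 | intermediate
14 | triethylammonium 5,4'-di-O-benzylrhamnazin 3-sulfate | COc1cc(OCc5ccccc5)c2c(=O)c(OS(=O)(=O)[O-])c(-c3ccc(OCc4ccccc4)c(OC)c3)oc2c1.CC[NH+](CC)CC | intermediate
15 | triethylammonium rhamnazin 3-sulfate (formed in the flask) | COc1cc(O)c2c(=O)c(OS(=O)(=O)[O-])c(-c3ccc(O)c(OC)c3)oc2c1.CC[NH+](CC)CC | intermediate
16 | rhamnazin 3-O-sulfate | COc1cc(O)c2c(=O)c(OS(=O)(=O)O)c(-c3ccc(O)c(OC)c3)oc2c1 | target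

Total step count: 8. Longest linear sequence: 8 steps (1 → 16); 2 and 4 are purchased and enter at steps 1 and 2.

Steps most likely to fail

Step 3 (key step). After ring opening the chain may close in other modes (re-lactonisation, 4-pyranone formation by displacement of the enol-ether methoxy group), may be cut by retro-Claisen attack of methoxide on the diketone, or may suffer irreversible methoxide addition to the enone. The fallback leaves the pyranone approach for a Claisen–Schmidt construction of the same chalcone; it sets out from aldehyde 1 and comes back to the route at 9. Purchased 1-(2,6-dihydroxy-4-methoxyphenyl)ethanone would be mono-protected (MOMCl, iPr2NEt, CH2Cl2; the second hydroxyl stays chelated to the ketone) to give 1-[2-hydroxy-4-methoxy-6-(methoxymethoxy)phenyl]ethanone F1. Aldol condensation of F1 with 1 (KOH, EtOH, rt) should give (E)-3-[4-(benzyloxy)-3-methoxyphenyl]-1-[2-hydroxy-4-methoxy-6-(methoxymethoxy)phenyl]prop-2-en-1-one F2. Removal of the MOM group (HCl, MeOH) returns 9; any flavanone formed in that acidic step is an equally good feed for step 4.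

Step 2. The pyranone anion may add in conjugate fashion to the enamide, metalation may occur at a ring carbon instead of the methyl group, or proton transfer may quench the anion before acylation. The fallback replaces acyl substitution by addition to an aldehyde followed by oxidation; it sets out from 3 (with 4) and comes back at 7. DIBAL-H (THF, −78 °C) should reduce 3 to (2E)-3-[4-(benzyloxy)-3-methoxyphenyl]prop-2-enal F3. The lithiated pyranone 5 adds 1,2 to this aldehyde, a well-known reaction of this anion, to give racemic 6-[(3E)-4-[4-(benzyloxy)-3-methoxyphenyl]-2-hydroxybut-3-en-1-yl]-4-methoxy-2H-pyran-2-one F4. Oxidation of the allylic alcohol (MnO2, CH2Cl2, or Dess–Martin periodinane) gives 7.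

Step 6. Epoxidation of the electron-poor chromone double bond may be slow enough for the dioxirane to attack benzylic C–H bonds or the electron-rich rings, or the epoxide may open without giving the enol. The fallback installs the C3 oxygen during ring C closure by the Algar–Flynn–Oyamada reaction; it sets out from 9 and comes back at 13. Mono-benzylation of 9 (BnBr, 1 equiv, K2CO3, acetone; the second hydroxyl remains chelated) should give (E)-1-[2-(benzyloxy)-6-hydroxy-4-methoxyphenyl]-3-[4-(benzyloxy)-3-methoxyphenyl]prop-2-en-1-one F5. Alkaline hydrogen peroxide (30% H2O2, aq NaOH, MeOH, 0 °C → rt) then converts F5 into 13 by oxidative cyclisation. Aurone formation is the known side path for 6'-alkoxy chalcones, which is why this is the fallback and not the main route.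

Further compounds
F1 | step 3 | 1-[2-hydroxy-4-methoxy-6-(methoxymethoxy)phenyl]ethanone | COCOc1cc(OC)cc(O)c1C(C)=O
F2 | step 3 | (E)-3-[4-(benzyloxy)-3-methoxyphenyl]-1-[2-hydroxy-4-methoxy-6-(methoxymethoxy)phenyl]prop-2-en-1-one | COCOc1cc(OC)cc(O)c1C(=O)/C=C/c1ccc(OCc2ccccc2)c(OC)c1
F3 | step 2 | (2E)-3-[4-(benzyloxy)-3-methoxyphenyl]prop-2-enal | O=C/C=C/c1ccc(OCc2ccccc2)c(OC)c1
F4 | step 2 | racemic 6-[(3E)-4-[4-(benzyloxy)-3-methoxyphenyl]-2-hydroxybut-3-en-1-yl]-4-methoxy-2H-pyran-2-one | COC1=CC(=O)OC(CC(O)/C=C/c2ccc(OCc3ccccc3)c(OC)c2)=C1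
F5 | step 6 | (E)-1-[2-(benzyloxy)-6-hydroxy-4-methoxyphenyl]-3-[4-(benzyloxy)-3-methoxyphenyl]prop-2-en-1-one | COc1cc(O)c(C(=O)/C=C/c2ccc(OCc3ccccc3)c(OC)c2)c(OCc2ccccc2)c1
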